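Cuts: (a) the sp2–sp2 bond from ring B carbon B1 to the styrenyl carbon C1, (b) the ester bond O4–C(=O), (c) the diaryl ether bond from oxygen to C5 of ring A, (d) the C3–C4 bond of the diol chain.
Enabling feature: the run O3–C3H–C2H=C1H–B1 with its Z alkene is a masked 2,5-dihydro-1,2-oxasilole. With Si in the place of B1 and bonded to O3, the five-membered ring (O3, Si, C1, C2, C3) can hold only the cis alkene.
Forward order: rings A and B are bought and joined through oxygen, and the C9 chain is attached as the ester. Metathesis closes the oxasilole, and the last step exchanges Si for B1, closing the 12-membered lactone while the small ring is cut out.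
Stereochemistry: C3 and C4 (S,S, syn) arise together in one reagent-controlled (Z)-γ-alkoxyallylboration of hexanal, with Ipc groups from (−)-α-pinene. The Z alkene is fixed by the oxasilole and passed on with retention.
Key step: step 11

Remark: chain atoms keep the non-1-ene locants throughout (C1=C2 alkene, C3 allylic carbinol, C4 acyloxy carbinol, O3 and O4 their oxygens). Ring A is the 2-methylbenzoate ring and ring B the iodo/hydroxy ring, with B1 the carbon that bears iodine. The boronic acid, 2-iodo-6-methoxyphenol and the chiral borane are taken to be catalogue items.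

Step 1
Reactants: 1 allyl alcohol
Product: 2 allyl methoxymethyl ether
Conditions: MOMCl, iPr2NEt, CH2Cl2, 0 °C to rt; distillation
Reagents that add atoms: chloromethyl methyl ether, COCCl
Why: O-alkylation of a primary alcohol by the very electrophilic α-chloro ether, with a hindered amine as acid scavenger, is a standard acetal protection that leaves the alkene untouched.

Step 2
Reactants: 2 allyl methoxymethyl ether; 3 (+)-B-methoxydiisopinocampheylborane, from (−)-α-pinene; 4 hexanal
Product: 9 (3S,4S)-3-(methoxymethoxy)non-1-en-4-ol, via Z-allyllithium 5 (not isolated), via lithium borate 6 (not isolated), via Z-alkoxyallylborane 7 (not isolated), via borinic ester 8 (not isolated)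
Conditions: sec-BuLi, THF, −78 °C; 3, −78 °C; BF3·OEt2, then 4, −78 °C; NaOH, H2O2, 0 °C to rt
Reagents that add atoms: none
Why: In this Brown asymmetric (Z)-γ-alkoxyallylboration, Li–O chelation holds 5 in the Z form, boron is taken up at the carbon remote from oxygen, BF3 strips methoxide from 6, and 7 adds to hexanal through a closed chair (Zimmerman–Traxler) transition state in which the Z enol ether geometry becomes the syn C3/C4 relation and the isopinocampheyl groups of the (−)-α-pinene series direct attack to the Re face of the aldehyde, which should give the (3S,4S) isomer with O4 free and O3 masked.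

Step 3
Reactants: 10 3-(methoxycarbonyl)-4-methylphenylboronic acid; 11 2-iodo-6-methoxyphenol
Product: 12 methyl 5-(2-iodo-6-methoxyphenoxy)-2-methylbenzoate
Conditions: Cu(OAc)2, pyridine, 4 Å MS, CH2Cl2, dry air, rt (10 in excess)
Reagents that add atoms: none
Why: Chan–Lam oxidative O-arylation runs at room temperature by aryl transfer from boron to copper and C–O bond formation at copper, and it accepts ortho-iodo and di-ortho-substituted phenols because no zerovalent metal able to insert into the C–I bond is present.

Step 4
Reactants: 12 methyl 5-(2-iodo-6-methoxyphenoxy)-2-methylbenzoate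
Product: 14 methyl 5-(2-hydroxy-6-iodophenoxy)-2-methylbenzoate, via aryloxydibromoborane 13 (not isolated)
Conditions: BBr3, CH2Cl2, −78 to 0 °C; H2O
Reagents that add atoms: none
Why: In this Lewis-acid ether cleavage BBr3 binds the alkyl aryl ether oxygen and bromide removes the methyl group by SN2, whereas the diaryl ether offers no sp3 carbon and the methyl ester reacts more slowly at or below 0 °C (any ester lost here merges with the product of step 5).

Step 5
Reactants: 14 methyl 5-(2-hydroxy-6-iodophenoxy)-2-methylbenzoate
Product: 15 5-(2-hydroxy-6-iodophenoxy)-2-methylbenzoic acid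
Conditions: LiOH, THF–MeOH–H2O, 40 °C; 1 M HCl
Reagents that add atoms: lithium hydroxide, [Li+].[OH-]
Why: Acyl–oxygen saponification of a methyl benzoate with a single ortho substituent needs only gentle warming, and neither the aryl iodide nor the diaryl ether reacts with hydroxide at this temperature.

Step 6
Reactants: 15 5-(2-hydroxy-6-iodophenoxy)-2-methylbenzoic acid
Product: 17 5-[2-(tert-butyldimethylsilyloxy)-6-iodophenoxy]-2-methylbenzoic acid, via bis-silyl derivative 16 (not isolated)
Conditions: TBSCl, imidazole, DMF, rt; AcOH–THF–H2O, rt, short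
Reagents that add atoms: tert-butyldimethylsilyl chloride, CC(C)(C)[Si](C)(C)Cl
Why: Exhaustive imidazole-promoted silylation followed by brief dilute-acid hydrolysis exploits the much greater lability of a silyl ester than of an aryl silyl ether.

Step 7
Reactants: 17 5-[2-(tert-butyldimethylsilyloxy)-6-iodophenoxy]-2-methylbenzoic acid; 9 (3S,4S)-3-(methoxymethoxy)non-1-en-4-ol
Product: 19 (3S,4S)-3-(methoxymethoxy)non-1-en-4-yl 5-[2-(tert-butyldimethylsilyloxy)-6-iodophenoxy]-2-methylbenzoate, via mixed anhydride 18 (not isolated)
Conditions: 2,4,6-Cl3C6H2COCl, Et3N, toluene, rt; 9, DMAP, toluene, rt to 40 °C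
Reagents that add atoms: none
Why: In this Yamaguchi esterification, DMAP-catalysed acyl transfer from 18 takes place at the toluoyl carbonyl (one ortho substituent against two ortho chlorines) onto the only free hydroxyl, O4, with C4 unchanged because no C–O bond of the alcohol is broken.

Step 8
Reactants: 19 (3S,4S)-3-(methoxymethoxy)non-1-en-4-yl 5-[2-(tert-butyldimethylsilyloxy)-6-iodophenoxy]-2-methylbenzoate
Product: 20 (3S,4S)-3-hydroxynon-1-en-4-yl 5-[2-(tert-butyldimethylsilyloxy)-6-iodophenoxy]-2-methylbenzoate
Conditions: ZnBr2, n-PrSH, CH2Cl2, 0 °C, minutes; sat. NaHCO3; crude product used at once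
Reagents that add atoms: none
Why: In this Lewis acid/soft nucleophile acetal cleavage ZnBr2 activates the formaldehyde acetal and the thiol captures the methoxymethyl unit within minutes, a window in which aryl silyl ethers, benzoates, terminal alkenes and aryl iodides persist and the aroyl group should stay on O4.

Step 9
Reactants: 20 (3S,4S)-3-hydroxynon-1-en-4-yl 5-[2-(tert-butyldimethylsilyloxy)-6-iodophenoxy]-2-methylbenzoate; 21 chlorodimethylvinylsilane
Product: 22 (3S,4S)-3-[(ethenyldimethylsilyl)oxy]non-1-en-4-yl 5-[2-(tert-butyldimethylsilyloxy)-6-iodophenoxy]-2-methylbenzoate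
Conditions: imidazole, CH2Cl2, 0 °C
Reagents that add atoms: none
Why: Imidazole-assisted O-silylation of a secondary allylic alcohol by an unhindered chlorosilane is fast at 0 °C, so O3 is capped before the neighbouring aroyl group can move.

Step 10
Reactants: 22 (3S,4S)-3-[(ethenyldimethylsilyl)oxy]non-1-en-4-yl 5-[2-(tert-butyldimethylsilyloxy)-6-iodophenoxy]-2-methylbenzoate
Product: 23 (1S)-1-[(5S)-2,2-dimethyl-2,5-dihydro-1,2-oxasilol-5-yl]hexyl 5-[2-(tert-butyldimethylsilyloxy)-6-iodophenoxy]-2-methylbenzoate
Conditions: Mo(N-2,6-iPr2C6H3)(CHCMe2Ph)[OCMe(CF3)2]2 (5–8 mol %), benzene, rt, argon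
Reagents that add atoms: none
Why: Ring-closing metathesis of allylic dimethylvinylsilyl ethers to five-membered cycloalkenylsiloxanes is established with this highly active molybdenum imido alkylidene, which accepts the sluggish vinylsilane, tolerates esters, silyl ethers and aryl iodides and is driven by loss of ethene, while the ring size enforces the cis alkene and C3 is untouched.

Step 11
Reactants: 23 (1S)-1-[(5S)-2,2-dimethyl-2,5-dihydro-1,2-oxasilol-5-yl]hexyl 5-[2-(tert-butyldimethylsilyloxy)-6-iodophenoxy]-2-methylbenzoate
Product: 26 target macrolactone CNP0319567.1 (3S,4S,1Z), via Z-alkenylsilanol 24 (not isolated), via 13-membered palladacycle 25 (not isolated)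
Conditions: [Pd(C3H5)Cl]2 (10 mol %), TBAF·3H2O (10 equiv), THF, rt; 23 in THF added by syringe pump (final ≤0.01 M); aq. NH4Cl
Reagents that add atoms: none
Why: Hydrated fluoride removes the phenolic silyl group and opens the oxasilole to the fluoride-activated Z-alkenylsilanol 24, zerovalent palladium released from [Pd(C3H5)Cl]2 inserts into the B1–I bond, intramolecular transfer of the alkenyl group from silicon to divalent palladium gives the 13-membered diorganopalladium ring 25, and reductive elimination forms the B1–C1 bond. The closest known reaction type is the fluoride-promoted intramolecular Hiyama–Denmark coupling of metathesis-derived cycloalkenylsiloxanes bearing a tethered sp2 iodide, which closes nine- to twelve-membered rings, backed by the intermolecular coupling of the same five-membered siloxanes with aryl iodides. The 12-membered lactone closes by contraction of palladacycle 25 (macrocyclization at an sp2–sp2 bond, alkene endocyclic), while the five-membered O–Si ring is excised rather than retained. No new stereocentre is formed: C3 and C4 are spectators, and the Z alkene is inherited because transmetalation and reductive elimination both proceed with retention at C1. Cyclization has to beat oligomerization and protodesilylation, which slow addition into excess fluoride and catalyst at high dilution and the cis-bent chain that holds C1 near B1 should secure. The aroyl group has to stay on O4, which the ortho-methyl shielding of the carbonyl, the strain of the 11-membered isomer and the water-tempered basicity of TBAF at room temperature should favour.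

Compound list
1 | allyl alcohol | C=CCO | starting material
2 | allyl methoxymethyl ether | C=CCOCOC | intermediate
3 | (+)-B-methoxydiisopinocampheylborane, from (−)-α-pinene | COB([C@H]1C[C@H]2C[C@@H]([C@@H]1C)C2(C)C)[C@H]1C[C@H]2C[C@@H]([C@@H]1C)C2(C)C | starting material
4 | hexanal | CCCCCC=O | starting material
5 | (Z)-3-(methoxymethoxy)allyllithium, formed in the flask | [Li]C/C=C\OCOC | intermediate
6 | lithium [(Z)-3-(methoxymethoxy)allyl](methoxy)diisopinocampheylborate, formed in the flask | [Li+].CO[B-](C/C=C\OCOC)([C@H]1C[C@H]2C[C@@H]([C@@H]1C)C2(C)C)[C@H]1C[C@H]2C[C@@H]([C@@H]1C)C2(C)C | intermediate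
7 | [(Z)-3-(methoxymethoxy)allyl]diisopinocampheylborane, formed in the flask | COCO/C=C\CB([C@H]1C[C@H]2C[C@@H]([C@@H]1C)C2(C)C)[C@H]1C[C@H]2C[C@@H]([C@@H]1C)C2(C)C | intermediate
8 | (3S,4S)-3-(methoxymethoxy)non-1-en-4-yl diisopinocampheylborinate, formed in the flask | CCCCC[C@H](OB([C@H]1C[C@H]2C[C@@H]([C@@H]1C)C2(C)C)[C@H]1C[C@H]2C[C@@H]([C@@H]1C)C2(C)C)[C@@H](OCOC)C=C | intermediate
9 | (3S,4S)-3-(methoxymethoxy)non-1-en-4-ol | CCCCC[C@H](O)[C@@H](OCOC)C=C | intermediate
10 | 3-(methoxycarbonyl)-4-methylphenylboronic acid | COC(=O)c1cc(B(O)O)ccc1C | starting material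
11 | 2-iodo-6-methoxyphenol | COc1cccc(I)c1O | starting material
12 | methyl 5-(2-iodo-6-methoxyphenoxy)-2-methylbenzoate | COC(=O)c1cc(Oc2c(I)cccc2OC)ccc1C | intermediate
13 | methyl 5-[2-(dibromoboranyloxy)-6-iodophenoxy]-2-methylbenzoate, formed in the flask | COC(=O)c1cc(Oc2c(I)cccc2OB(Br)Br)ccc1C | intermediate
14 | methyl 5-(2-hydroxy-6-iodophenoxy)-2-methylbenzoate | COC(=O)c1cc(Oc2c(I)cccc2O)ccc1C | intermediate
15 | 5-(2-hydroxy-6-iodophenoxy)-2-methylbenzoic acid | OC(=O)c1cc(Oc2c(I)cccc2O)ccc1C | intermediate
16 | tert-butyldimethylsilyl 5-[2-(tert-butyldimethylsilyloxy)-6-iodophenoxy]-2-methylbenzoate, formed in the flask | CC(C)(C)[Si](C)(C)OC(=O)c1cc(Oc2c(I)cccc2O[Si](C)(C)C(C)(C)C)ccc1C | intermediate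
17 | 5-[2-(tert-butyldimethylsilyloxy)-6-iodophenoxy]-2-methylbenzoic acid | OC(=O)c1cc(Oc2c(I)cccc2O[Si](C)(C)C(C)(C)C)ccc1C | intermediate
18 | 5-[2-(tert-butyldimethylsilyloxy)-6-iodophenoxy]-2-methylbenzoic 2,4,6-trichlorobenzoic anhydride, formed in the flask | O=C(OC(=O)c1c(Cl)cc(Cl)cc1Cl)c1cc(Oc2c(I)cccc2O[Si](C)(C)C(C)(C)C)ccc1C | intermediate
19 | (3S,4S)-3-(methoxymethoxy)non-1-en-4-yl 5-[2-(tert-butyldimethylsilyloxy)-6-iodophenoxy]-2-methylbenzoate | CCCCC[C@H](OC(=O)c1cc(Oc2c(I)cccc2O[Si](C)(C)C(C)(C)C)ccc1C)[C@@H](OCOC)C=C | intermediate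
20 | (3S,4S)-3-hydroxynon-1-en-4-yl 5-[2-(tert-butyldimethylsilyloxy)-6-iodophenoxy]-2-methylbenzoate | CCCCC[C@H](OC(=O)c1cc(Oc2c(I)cccc2O[Si](C)(C)C(C)(C)C)ccc1C)[C@@H](O)C=C | intermediate
21 | chlorodimethylvinylsilane | C=C[Si](C)(C)Cl | starting material
22 | (3S,4S)-3-[(ethenyldimethylsilyl)oxy]non-1-en-4-yl 5-[2-(tert-butyldimethylsilyloxy)-6-iodophenoxy]-2-methylbenzoate | CCCCC[C@H](OC(=O)c1cc(Oc2c(I)cccc2O[Si](C)(C)C(C)(C)C)ccc1C)[C@@H](O[Si](C)(C)C=C)C=C | intermediate
23 | (1S)-1-[(5S)-2,2-dimethyl-2,5-dihydro-1,2-oxasilol-5-yl]hexyl 5-[2-(tert-butyldimethylsilyloxy)-6-iodophenoxy]-2-methylbenzoate | CCCCC[C@H](OC(=O)c1cc(Oc2c(I)cccc2O[Si](C)(C)C(C)(C)C)ccc1C)[C@H]3O[Si](C)(C)C=C3 | intermediate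
24 | (1Z,3S,4S)-3-hydroxy-1-[hydroxy(dimethyl)silyl]non-1-en-4-yl 5-(2-hydroxy-6-iodophenoxy)-2-methylbenzoate, formed in the flask | CCCCC[C@H](OC(=O)c1cc(Oc2c(I)cccc2O)ccc1C)[C@@H](O)/C=C\[Si](C)(C)O | intermediate
25 | 13-membered aryl(Z-alkenyl)palladium ring: 26 with divalent palladium inserted between B1 and C1, ligands omitted, formed in the flask | CCCCC[C@@H]1OC(=O)c2cc(ccc2C)Oc2c(O)cccc2[Pd]/C=C\[C@@H]1O | intermediate
26 | CNP0319567.1: 12-membered lactone in which O4 of the (3S,4S) chain carries the 2-methylbenzoyl carbonyl of ring A, C5 of ring A is linked through oxygen to the ring B carbon between B1 and the phenol carbon, B1 bears the Z C1=C2 alkene, O3 is a free hydroxyl and C4 bears n-pentyl | CCCCC[C@@H]1OC(=O)c2cc(ccc2C)Oc2c(O)cccc2/C=C\[C@@H]1O | target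

Total steps: 11. Longest linear sequence: 9 steps (steps 3 to 11, from 10 and 11 to 26). The chain fragment adds 2 steps in a parallel branch.

Steps most likely to fail

Step 11. Chain growth between molecules, loss of silicon by protonation before transmetalation, and a base-induced shift of the aroyl group from O4 to O3 may all outpace ring closure. The fallback sets out from 19 and comes back at 26, and it closes the ring at the alkene instead of at the aryl–alkenyl bond.
- Stille vinylation of the aryl iodide of 19 with tributyl(vinyl)stannane and Pd(PPh3)4 in toluene is neutral enough for the aryl silyl ether. It would give (3S,4S)-3-(methoxymethoxy)non-1-en-4-yl 5-[2-(tert-butyldimethylsilyloxy)-6-ethenylphenoxy]-2-methylbenzoate F1.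
- Z-selective macrocyclic ring-closing metathesis of the styrenyl and allylic vinyl groups follows, with the monoaryloxide pyrrolide alkylidene Mo(N-2,6-iPr2C6H3)(CHCMe2Ph)(NC4H2-2,5-Me2)(O-2,6-(2,4,6-iPr3C6H2)2C6H3) at high dilution under reduced pressure. It would give the O3-methoxymethyl ring B O-silyl Z macrolactone F2.
- ZnBr2/n-PrSH as in step 8 would free O3 to give the ring B O-silyl Z macrolactone F3, and TBAF buffered with AcOH would release the phenol to give 26.
- The alkene geometry then rests on catalyst control instead of on a template.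

Step 3. Slow aryl transfer to the crowded, di-ortho-substituted phenol may let protodeboronation and oxidative homocoupling consume the electron-poor boronic acid. The fallback sets out from 10 and 11 and comes back at 12, and it replaces copper by metal-free O-arylation with a diaryliodonium salt.
- 4-Iodoanisole is oxidised with mCPBA and BF3·OEt2 in CH2Cl2 and treated with 10. This would give (4-methoxyphenyl)[3-(methoxycarbonyl)-4-methylphenyl]iodonium tetrafluoroborate F4.
- Phenol 11 with t-BuOK in THF should then receive the less electron-rich-blocked aryl group, that is the ester-bearing ring rather than the anisyl ring, by ligand coupling at iodine. This reaction type accepts hindered and halogenated phenols, and it would give 12.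

Step 8. The Lewis acid/thiol pair may erode the phenolic silyl ether or promote the shift of the aroyl group from O4 to the freed O3 before the acetal is fully cleaved. The fallback sets out from 4 (with 3 and 17) and comes back at 20, and it masks O3 with a group that leaves by oxidation.
- The allylboration protocol of step 2 is run on bought allyl 4-methoxyphenyl ether in place of 2, a known variant. It would give (3S,4S)-3-(4-methoxyphenoxy)non-1-en-4-ol F5.
- Esterification with 17 through 18 as in step 7 would give (3S,4S)-3-(4-methoxyphenoxy)non-1-en-4-yl 5-[2-(tert-butyldimethylsilyloxy)-6-iodophenoxy]-2-methylbenzoate F6.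
- (NH4)2Ce(NO3)6 in MeCN–H2O at 0 °C would then oxidise the much more electron-rich dialkoxybenzene ring selectively and release 20 without Lewis acid or thiol.

Further compounds
F1 | step 11 | (3S,4S)-3-(methoxymethoxy)non-1-en-4-yl 5-[2-(tert-butyldimethylsilyloxy)-6-ethenylphenoxy]-2-methylbenzoate | CCCCC[C@H](OC(=O)c1cc(Oc2c(C=C)cccc2O[Si](C)(C)C(C)(C)C)ccc1C)[C@@H](OCOC)C=C
F2 | step 11 | O3-methoxymethyl ring B O-(tert-butyldimethylsilyl) derivative of 26 (3S,4S,1Z) | CCCCC[C@@H]1OC(=O)c2cc(ccc2C)Oc2c(O[Si](C)(C)C(C)(C)C)cccc2/C=C\[C@@H]1OCOC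
F3 | step 11 | ring B O-(tert-butyldimethylsilyl) ether of 26 (3S,4S,1Z) | CCCCC[C@@H]1OC(=O)c2cc(ccc2C)Oc2c(O[Si](C)(C)C(C)(C)C)cccc2/C=C\[C@@H]1O
F4 | step 3 | (4-methoxyphenyl)[3-(methoxycarbonyl)-4-methylphenyl]iodonium tetrafluoroborate | COC(=O)c1cc(ccc1C)[I+]c1ccc(OC)cc1.F[B-](F)(F)F
F5 | step 8 | (3S,4S)-3-(4-methoxyphenoxy)non-1-en-4-ol | CCCCC[C@H](O)[C@@H](Oc1ccc(OC)cc1)C=C
F6 | step 8 | (3S,4S)-3-(4-methoxyphenoxy)non-1-en-4-yl 5-[2-(tert-butyldimethylsilyloxy)-6-iodophenoxy]-2-methylbenzoate | CCCCC[C@H](OC(=O)c1cc(Oc2c(I)cccc2O[Si](C)(C)C(C)(C)C)ccc1C)[C@@H](Oc1ccc(OC)cc1)C=C
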